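## The problem

The target 20 is an isocoumarin (ring A fused to a pyranone: C1 carbonyl, O2, C3 pentyl) whose C8 oxygen carries ring B, a 2,4-dihydroxy-6-pentylphenyl group. It has no stereocenter, so nothing has to be controlled or relayed in space; every selectivity question is regiochemical. The hard bond is the diaryl ether. Its oxygen sits on C8, between C7–H and the carbonyl-bearing C8a, and on C1', between the C2' oxygen and the C6' pentyl chain, and ring B is far too electron-rich to serve as an electrophile. Ring A is 1,2,3,5-tetrasubstituted with three contiguous substituted carbons (C4a, C8a, C8), a pattern that stepwise aromatic substitution reaches poorly. The three phenols, two of them on the hydroxyhydroquinone-like ring B, are prone to oxidation, and the enol lactone opens with hydroxide or alkoxide, so the phenols should stay masked as robust ethers and the lactone should be closed late without base. The enabling feature is the sequence C8(O)–C8a(C1)–C4a(C4) on ring A: an oxygen nucleophile and a one-carbon electrophile on neighbouring carbons are what a C8–C8a aryne takes up in one event, and a group on C4a can both steer that addition and later supply C4 and C3.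

## Retrosynthesis

**Unmasking (three O–CH3 bonds; 20 from 18).** The last operation cuts the three methyl ethers of 18, through the borate 19 that forms in the flask. Methyl is preferred over benzyl, silyl or acetal groups because ring A must pass an alkyllithium, fluoride and an aryl anion, and ring B a peracid; simple alkyl ethers pass all of these, and the choice makes 1 the natural start for ring A. The price is one strongly Lewis-acidic step at the end, which a diaryl ether and an isocoumarin lactone are expected to tolerate. 18 has the full skeleton but none of the oxidation-prone phenols.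

**Lactone (O2–C3; 18 from 17).** 18 is opened at O2–C3 to the alkynyl benzoic acid 17. A cut at C1–O2 would need a C3 ketone enol, and a cut at C3–C4 or C4–C4a would turn the closure into a base-mediated condensation. The O2–C3 cut needs only a π-acid and keeps C3 and C4 at the alkyne oxidation level with the pentyl chain attached. The forward reaction must close 6-endo (oxygen to the pentyl-bearing carbon) and not 5-exo. 17 has one ring less and no base-sensitive group.

**Key cut (C8–O and C8a–C1; 17 from 7, 13 and 14).** 17 is cut at two bonds on neighbouring carbons, leading to silyl triflate 7, phenol 13 and carbon dioxide 14, that is, to aryne 16 placed between a nucleophile and an electrophile. A single cut at C8–O would ask a metal-catalysed or addition–elimination ether synthesis to join a phenol with two ortho substituents to a carbon flanked by a carboxyl. A cut at C1'–O is ruled out by the three donor oxygens of ring B. The aryne carbon has no ligand sphere and only hydrogen on its C7 side, so it is the least hindered electrophile ring A can offer, and the anion left at C8a sits exactly where the carboxyl is wanted. The cut divides the molecule into two fragments of three steps each. The forward reaction must put oxygen on C8 and not C8a, and must carboxylate the C8a anion before it finds a proton.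

**Ring A fragment (aryl–alkynyl bond, then C–Si and O–S, then two C–I; 7 from 5 and 6, 5 from 2, 2 from 1).** 7 is cut at the future C4a–C4 bond to iodo silyl triflate 5 and hept-1-yne 6. The alkyne enters after the triflate because a free ortho-alkynyl phenol would cyclise to a benzofuran under coupling conditions, and iodide is the handle because it reacts long before a hindered aryl triflate. 5 goes back, through silyl ether 3 and lithium phenoxide 4, to the symmetric diiodophenol 2: one iodine becomes the silicon site and the other remains as the coupling handle, so no silyl arene has to be halogenated. 2 comes from 1 by double ortho iodination. The forward sequence asks for mono-selective iodine–lithium exchange.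

**Ring B fragment (C1'–O, C–CHO, O–CH3; 13 from 11, 11 from 9, 9 from 8).** 13 is cut at C1'–O to aldehyde 11 (through formate 12), 11 at the formyl carbon to 9 (through iminium salt 10), and 9 at its methyl ethers to olivetol 8, which already carries the pentyl chain. Direct hydroxylation of 9 would not be regioselective. Formylation goes para to one methoxy group and ortho to the other, and oxygen insertion then puts the hydroxyl on exactly that carbon. All three reactions are standard for this substitution pattern.

## Roads not taken

**Alternative 1:** Ring B is grown on the C8 oxygen instead of being brought in. The cut removes four ring B bonds (C1'–C2', C2'–C3', C4'–C5', C5'–C6') and leads to diazoketone A2, an isocoumarin whose C8 oxygen carries a 2-(diazoacetyl)hept-1-enyl group, and ethoxyacetylene A3.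
- Forward key step: light converts A2 to a vinylketene by Wolff rearrangement, A3 adds [2+2], and on heating the cyclobutenone opens (four electrons) and the dienylketene closes (six electrons) to the phenol A1, 8-(4-ethoxy-2-hydroxy-6-pentylphenoxy)-6-methoxy-3-pentylisocoumarin.
- Merits: the ether is never made between two aromatic rings, so its steric problem disappears. The C2' hydroxyl arrives free, C4' is differentiated, and the ynol ether polarity fixes the ring B pattern.
- Weak points: A2 requires a preformed isocoumarin with a free C8 hydroxyl, which is hydrogen-bonded to C1=O and poorly nucleophilic. That hydroxyl must be O-vinylated to a β-aryloxy enone and then converted to a diazoketone, at least five steps beyond an isocoumarin that itself needs five or six. The isocoumarin chromophore competes for the light used in the Wolff step, and its C3–C4 bond can enter photocycloadditions. The sequence is linear and is estimated at fourteen steps or more.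
- Comparison: this road is better in that it poses no regiochemical question on ring A and no competition between CO2 and a proton. The chosen plan sets against that two three-step fragments, nine steps in all, and a key step run in the dark at or below room temperature on simple, stable partners.

**Alternative 2:** Ring A is made by cycloaddition. The cut is at C7–C8 and C4a–C8a, giving the aryloxypropiolate A5 (made from 13) and the siloxydiene A6 (4-methoxy-2-silyloxypenta-1,3-diene).
- Forward key step: on heating, the CH2 end of A6 bonds to the aryloxy-bearing alkyne carbon and the methoxy-bearing end to the ester-bearing carbon. Loss of the methoxy group and of silicon aromatises the adduct to benzoate A4, methyl 2-(2,4-dimethoxy-6-pentylphenoxy)-4-hydroxy-6-methylbenzoate.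
- Merits: the ether oxygen is attached to an sp carbon before ring A exists, which tolerates the two ortho groups of ring B. The polarity of diene and dienophile is matched, the C6 hydroxyl emerges free, and the reaction class is known.
- Weak points: the aryloxy donor on the β-carbon makes A5 a push–pull alkyne and a sluggish dienophile, and the diene end that must bond to C8a is fully substituted. A4 also lacks C3, C4-bound functionality and the pentyl chain: the C4a methyl must be laterally metalated with a strong amide base next to a doubly ortho-substituted ester, acylated and cyclodehydrated, after the C6 hydroxyl has been protected. That is four further steps, roughly twelve in total.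
- Comparison: this road rests on a known reaction type, which the chosen key step does not. The chosen plan offers in return that its ring A partner already carries the alkyne, so C3, C4 and the pentyl chain arrive with it and the lactone closes in one catalytic step.

**Alternative 3:** Ring A and the new lactone are formed together from the methoxypyrone A8 (4-methoxy-6-pentylpyran-2-one) and the aryloxycrotonate A9 (from 13). The cut is at C8a–C4a, C7–C6 and C1–O2.
- Forward key step: the lithium dienolate of A9 displaces methoxide at pyrone C4 through its α-carbon, its γ-carbon attacks the pyrone carbonyl to close ring A while the old lactone opens, and the released enolate oxygen acylates on the ester to give A7, 8-(2,4-dimethoxy-6-pentylphenoxy)-6-hydroxy-3-pentylisocoumarin.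
- Merits: it is the most convergent plan. Both rings form in one operation from two small pieces, the C6 hydroxyl is differentiated, and the total could be about six steps.
- Weak points: three bond formations must each take one of several open courses. The dienolate can react at its α- or γ-carbon, and the pyrone can be attacked at C4, C6 or C2. The dienolate can deprotonate the C6 side chain of A8 instead of adding. A β-aryloxy ester enolate can also expel the aryloxide, which would destroy the ether oxygen the plan is built around.
- Comparison: in step count this road beats the chosen plan. The chosen plan concentrates its risk in one event whose regiochemistry follows known aryne behaviour, and it keeps a known-chemistry fallback that uses the same fragment 13.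

Key step: step 7

Remark: isocoumarin numbering (C1 carbonyl, O2, C3, C4, C4a, C5–C8, C8a) is used for ring A and primed numbers for ring B, with C1' on the ether oxygen; the target is achiral, so no stereodescriptors appear.

## Route

Step 1
Reactants: 1 4-methoxyphenol
Product: 2 2,6-diiodo-4-methoxyphenol
Conditions: BnMe3N·ICl2 (2.1 equiv), NaHCO3, CH2Cl2–MeOH, rt
Reagents that add atoms: benzyltrimethylammonium dichloroiodate, C[N+](C)(C)Cc1ccccc1.Cl[I-]Cl
Why: Electrophilic aromatic iodination under mild bicarbonate-buffered conditions; the hydroxyl is the stronger director and its para position is blocked, so both iodines enter ortho to it without an oxidant that could attack the hydroquinone monoether.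

Step 2
Reactants: 2 2,6-diiodo-4-methoxyphenol
Product: 5 2-iodo-4-methoxy-6-(trimethylsilyl)phenyl trifluoromethanesulfonate, via aryl silyl ether 3 (not isolated), via lithium phenoxide 4 (not isolated)
Conditions: (Me3Si)2NH, THF, reflux, then evaporation; n-BuLi (1.0 equiv), THF, −78 °C; (CF3SO2)2O, −78 °C to rt
Reagents that add atoms: hexamethyldisilazane, C[Si](C)(C)N[Si](C)(C)C; trifluoromethanesulfonic anhydride, O=S(=O)(OS(=O)(=O)C(F)(F)F)C(F)(F)F
Why: O-silylation, iodine–lithium exchange, 1,3 O-to-C silyl shift (retro-Brook rearrangement) and O-triflation, the standard one-flask entry to 2-silylaryl triflates from 2-halophenols; the second iodine should survive because the neutral diiodide 3 exchanges faster than the electron-rich anion 4.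

Step 3
Reactants: 5 2-iodo-4-methoxy-6-(trimethylsilyl)phenyl trifluoromethanesulfonate; 6 hept-1-yne
Product: 7 2-(hept-1-yn-1-yl)-4-methoxy-6-(trimethylsilyl)phenyl trifluoromethanesulfonate
Conditions: PdCl2(PPh3)2 (3 mol %), CuI (5 mol %), Et3N, THF, rt
Reagents that add atoms: none
Why: Sonogashira coupling; zerovalent palladium inserts into the C–I bond at room temperature long before it touches the hindered aryl triflate, and the aryl–silicon bond is inert in the absence of fluoride.

Step 4
Reactants: 8 olivetol
Product: 9 1,3-dimethoxy-5-pentylbenzene
Conditions: MeI, K2CO3, acetone, reflux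
Reagents that add atoms: iodomethane, CI
Why: Williamson O-methylation of both phenols; carbonate in acetone favours O- over C-alkylation of the resorcinol.

Step 5
Reactants: 9 1,3-dimethoxy-5-pentylbenzene
Product: 11 2,4-dimethoxy-6-pentylbenzaldehyde, via iminium chloride 10 (not isolated)
Conditions: POCl3, DMF, 0 °C to 70 °C; then H2O
Reagents that add atoms: N,N-dimethylformamide, CN(C)C=O; water, O
Why: Vilsmeier–Haack formylation; attack para to one methoxy group and ortho to the other (next to the pentyl chain) is preferred over the crowded carbon between the two methoxy groups, as with the lower homologue orcinol dimethyl ether, and water hydrolyses 10 to the aldehyde.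

Step 6
Reactants: 11 2,4-dimethoxy-6-pentylbenzaldehyde
Product: 13 2,4-dimethoxy-6-pentylphenol, via aryl formate 12 (not isolated)
Conditions: mCPBA, CH2Cl2, 0 °C to rt; then K2CO3 (cat.), MeOH, rt
Reagents that add atoms: 3-chloroperoxybenzoic acid, O=C(OO)c1cccc(Cl)c1
Why: Baeyer–Villiger (Dakin-type) oxidation; the electron-rich aryl group migrates in the Criegee intermediate in preference to hydrogen, and methanolysis of formate 12 frees the phenol on the carbon that carried the formyl group.

Step 7
Reactants: 7 2-(hept-1-yn-1-yl)-4-methoxy-6-(trimethylsilyl)phenyl trifluoromethanesulfonate; 13 2,4-dimethoxy-6-pentylphenol; 14 carbon dioxide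
Product: 17 2-(2,4-dimethoxy-6-pentylphenoxy)-6-(hept-1-yn-1-yl)-4-methoxybenzoic acid, via potassium phenoxide 15 (not isolated), via aryne 16 (not isolated)
Conditions: 13 (1.5 equiv), KH, THF, 0 °C; then 7 (1.0 equiv), CsF, 18-crown-6, CO2 (1 atm), THF, 0 °C to rt; aq. HCl work-up
Reagents that add atoms: none
Why: Proposed new method: fluoride attacks the silicon of 7 and triflate leaves to give aryne 16; the closest known reaction types are the three-component coupling of arynes with amines and CO2 to anthranilic acids and the O-arylation of phenoxides by arynes, which the step merges by using a phenoxide as the nucleophile. The oxygen of 15, whose ortho and para carbons are all substituted so that C-arylation is closed, adds to the aryne carbon that becomes C8, and the aryl anion left at C8a in an in-plane sp2 orbital captures CO2 to give the carboxylate, freed as 17 on acidification. No ring is closed and no stereocenter is formed. The selectivity needed is regiochemical, oxygen on C8 and not on C8a. The heptynyl group on C4a should secure it, because its sp carbon withdraws inductively and stabilises charge building on the adjacent C8a (the aryne is distorted toward attack at the distal carbon) and because it shields C8a, whereas the C6 methoxy group is one bond further from the reacting carbons and 4-substituted arynes show little bias. Carboxylation must outrun protonation, which is why 15 is made with KH (H2 is the only by-product), the solvent is THF and not acetonitrile, and the solution is saturated with CO2 before sparingly soluble CsF releases the aryne slowly. The phenoxide is used in excess over 7 so that the product carboxylate does not compete for the aryne.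

Step 8
Reactants: 17 2-(2,4-dimethoxy-6-pentylphenoxy)-6-(hept-1-yn-1-yl)-4-methoxybenzoic acid
Product: 18 8-(2,4-dimethoxy-6-pentylphenoxy)-6-methoxy-3-pentyl-1H-isochromen-1-one
Conditions: AgOSO2CF3 (10 mol %), CH2Cl2, rt
Reagents that add atoms: none
Why: Silver-catalysed cycloisomerisation of a 2-alkynylbenzoic acid; monovalent silver activates the alkyne and the neutral carboxyl oxygen adds anti at the pentyl-bearing carbon (6-endo-dig), which is the alkyl-substituted, more electron-poor terminus of the alkyne conjugated to the ortho carboxyl, and protodemetalation gives the isocoumarin.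

Step 9
Reactants: 18 8-(2,4-dimethoxy-6-pentylphenoxy)-6-methoxy-3-pentyl-1H-isochromen-1-one
Product: 20 8-(2,4-dihydroxy-6-pentylphenoxy)-6-hydroxy-3-pentyl-1H-isochromen-1-one, via tris(dibromoboryl) ether 19 (not isolated)
Conditions: BBr3 (6 equiv), CH2Cl2, −78 °C to rt; then H2O
Reagents that add atoms: none
Why: Lewis-acid ether cleavage; boron binds each methoxy oxygen and bromide attacks the methyl carbon, while the diaryl ether has no alkyl carbon to attack and isocoumarin lactones are known to survive these conditions, and water hydrolyses 19 to the triphenol.

## Compound list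

1 | 4-methoxyphenol | COc1ccc(O)cc1 | starting material
2 | 2,6-diiodo-4-methoxyphenol | COc1cc(I)c(O)c(I)c1 | intermediate
3 | (2,6-diiodo-4-methoxyphenoxy)trimethylsilane | COc1cc(I)c(O[Si](C)(C)C)c(I)c1 | intermediate
4 | lithium 2-iodo-4-methoxy-6-(trimethylsilyl)phenolate | COc1cc(I)c([O-])c([Si](C)(C)C)c1.[Li+] | intermediate
5 | 2-iodo-4-methoxy-6-(trimethylsilyl)phenyl trifluoromethanesulfonate | COc1cc(I)c(OS(=O)(=O)C(F)(F)F)c([Si](C)(C)C)c1 | intermediate
6 | hept-1-yne | CCCCCC#C | starting material
7 | 2-(hept-1-yn-1-yl)-4-methoxy-6-(trimethylsilyl)phenyl trifluoromethanesulfonate | CCCCCC#Cc1cc(OC)cc([Si](C)(C)C)c1OS(=O)(=O)C(F)(F)F | intermediate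
8 | olivetol (5-pentylbenzene-1,3-diol) | CCCCCc1cc(O)cc(O)c1 | starting material
9 | 1,3-dimethoxy-5-pentylbenzene | CCCCCc1cc(OC)cc(OC)c1 | intermediate
10 | N-[(2,4-dimethoxy-6-pentylphenyl)methylidene]-N-methylmethanaminium chloride | CCCCCc1cc(OC)cc(OC)c1C=[N+](C)C.[Cl-] | intermediate
11 | 2,4-dimethoxy-6-pentylbenzaldehyde | CCCCCc1cc(OC)cc(OC)c1C=O | intermediate
12 | 2,4-dimethoxy-6-pentylphenyl formate | CCCCCc1cc(OC)cc(OC)c1OC=O | intermediate
13 | 2,4-dimethoxy-6-pentylphenol | CCCCCc1cc(OC)cc(OC)c1O | intermediate
14 | carbon dioxide | O=C=O | starting material
15 | potassium 2,4-dimethoxy-6-pentylphenolate | CCCCCc1cc(OC)cc(OC)c1[O-].[K+] | intermediate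
16 | 3-(hept-1-yn-1-yl)-5-methoxybenzyne (1,2-didehydrobenzene) | CCCCCC#CC1=CC(OC)=CC#C1 | intermediate
17 | 2-(2,4-dimethoxy-6-pentylphenoxy)-6-(hept-1-yn-1-yl)-4-methoxybenzoic acid | CCCCCC#Cc1cc(OC)cc(Oc2c(OC)cc(OC)cc2CCCCC)c1C(=O)O | intermediate
18 | 8-(2,4-dimethoxy-6-pentylphenoxy)-6-methoxy-3-pentyl-1H-isochromen-1-one | CCCCCc1cc2cc(OC)cc(Oc3c(OC)cc(OC)cc3CCCCC)c2c(=O)o1 | intermediate
19 | 6-[(dibromoboranyl)oxy]-8-{2,4-bis[(dibromoboranyl)oxy]-6-pentylphenoxy}-3-pentyl-1H-isochromen-1-one | CCCCCc1cc2cc(OB(Br)Br)cc(Oc3c(OB(Br)Br)cc(OB(Br)Br)cc3CCCCC)c2c(=O)o1 | intermediate
20 | 8-(2,4-dihydroxy-6-pentylphenoxy)-6-hydroxy-3-pentyl-1H-isochromen-1-one | CCCCCc1cc2cc(O)cc(Oc3c(O)cc(O)cc3CCCCC)c2c(=O)o1 | target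

## Step count and least certain steps

Total: 9 steps. Longest linear sequence: 6 steps (steps 1, 2, 3, 7, 8, 9 from 1; equally steps 4, 5, 6, 7, 8, 9 from 8).

**Step 7 (key step, proposed new method).** Four processes may spoil it:
- protonation of the C8a aryl anion instead of carboxylation;
- addition of the phenoxide at the wrong aryne carbon, since the alkynyl bias is inferred and not demonstrated;
- reversible capture of the phenoxide by CO2 as its carbonate, which lowers the concentration of free nucleophile and may lead to O-arylation of the carbonate followed by acyl shift;
- base-induced 5-exo addition of the new carboxylate to the alkyne before work-up.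

Fallback with known reactions only, making the ether and the carboxyl in separate events: it sets out from 13 and returns at 17. Purchased 1-bromo-3-fluoro-5-methoxybenzene is lithiated between its two halogens with LiN(i-Pr)2 and quenched with DMF to give 2-bromo-6-fluoro-4-methoxybenzaldehyde F1. Nucleophilic aromatic substitution of its fluoride by 13 (K2CO3, DMF, 90 °C), activated by the ortho formyl group, gives 2-bromo-6-(2,4-dimethoxy-6-pentylphenoxy)-4-methoxybenzaldehyde F2. Sonogashira coupling with 6 (PdCl2(PPh3)2, CuI, Et3N, 60 °C) gives 2-(2,4-dimethoxy-6-pentylphenoxy)-6-(hept-1-yn-1-yl)-4-methoxybenzaldehyde F3, and Pinnick oxidation (NaClO2, NaH2PO4, 2-methylbut-2-ene, t-BuOH–H2O) gives 17.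

**Step 8.** Closure through the other alkyne carbon (5-exo-dig, to the alkylidene phthalide) may compete, because the regiochemistry of metal-catalysed cyclisations of 2-alkynylbenzoic acids depends on catalyst and counter-ion. Fallback by electrophilic cyclisation of the ester, from 17 back to 18: O-methylation (MeI, K2CO3, DMF) gives methyl 2-(2,4-dimethoxy-6-pentylphenoxy)-6-(hept-1-yn-1-yl)-4-methoxybenzoate F4. Iodine in CH2Cl2 induces attack of the ester carbonyl on the iodonium-activated alkyne with loss of the methyl group and gives 8-(2,4-dimethoxy-6-pentylphenoxy)-4-iodo-6-methoxy-3-pentyl-1H-isochromen-1-one F5. Palladium-catalysed formate reduction (Pd(OAc)2, PPh3, HCO2H, Et3N, DMF) removes the iodine and gives 18.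

**Step 2.** Exchange of both iodines, or incomplete exchange, would give mixtures, since mono-selectivity rests on a rate difference between 3 and 4; attack of the alkyllithium at silicon is a second possibility. Fallback that needs no selectivity between two halogens, from 1 back to 5: ortho bromination (N-bromosuccinimide, CH2Cl2) gives 2-bromo-4-methoxyphenol F6, and O-silylation gives (2-bromo-4-methoxyphenoxy)trimethylsilane F7. Bromine–lithium exchange, retro-Brook shift and aqueous quench give 4-methoxy-2-(trimethylsilyl)phenol F8. Base-mediated ortho iodination (I2, morpholine) gives 2-iodo-4-methoxy-6-(trimethylsilyl)phenol F9, where loss of silicon by ipso attack is the point to watch, and triflation ((CF3SO2)2O, pyridine) gives 5.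

**Step 9.** Cleavage of the C6 ether may lag, because this oxygen is conjugated with the lactone carbonyl and is a weaker Lewis base once boron sits on the carbonyl; forcing the reaction risks addition of HBr to the enol lactone. Fallback that splits the task by mechanism, from 18 to 20: BBr3 is used only until the two electron-rich ring B ethers are cleaved, giving 8-(2,4-dihydroxy-6-pentylphenoxy)-6-methoxy-3-pentyl-1H-isochromen-1-one F10. The remaining C6 methyl ether, activated toward nucleophilic attack at methyl by the para carbonyl, is then cleaved with chloride (LiCl, DMF, 140 °C) to give 20.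

## Further compounds

F1 | step 7 | 2-bromo-6-fluoro-4-methoxybenzaldehyde | COc1cc(F)c(C=O)c(Br)c1
F2 | step 7 | 2-bromo-6-(2,4-dimethoxy-6-pentylphenoxy)-4-methoxybenzaldehyde | CCCCCc1cc(OC)cc(OC)c1Oc1cc(OC)cc(Br)c1C=O
F3 | step 7 | 2-(2,4-dimethoxy-6-pentylphenoxy)-6-(hept-1-yn-1-yl)-4-methoxybenzaldehyde | CCCCCC#Cc1cc(OC)cc(Oc2c(OC)cc(OC)cc2CCCCC)c1C=O
F4 | step 8 | methyl 2-(2,4-dimethoxy-6-pentylphenoxy)-6-(hept-1-yn-1-yl)-4-methoxybenzoate | CCCCCC#Cc1cc(OC)cc(Oc2c(OC)cc(OC)cc2CCCCC)c1C(=O)OC
F5 | step 8 | 8-(2,4-dimethoxy-6-pentylphenoxy)-4-iodo-6-methoxy-3-pentyl-1H-isochromen-1-one | CCCCCc1oc(=O)c2c(Oc3c(OC)cc(OC)cc3CCCCC)cc(OC)cc2c1I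
F6 | step 2 | 2-bromo-4-methoxyphenol | COc1ccc(O)c(Br)c1
F7 | step 2 | (2-bromo-4-methoxyphenoxy)trimethylsilane | COc1ccc(O[Si](C)(C)C)c(Br)c1
F8 | step 2 | 4-methoxy-2-(trimethylsilyl)phenol | COc1ccc(O)c([Si](C)(C)C)c1
F9 | step 2 | 2-iodo-4-methoxy-6-(trimethylsilyl)phenol | COc1cc(I)c(O)c([Si](C)(C)C)c1
F10 | step 9 | 8-(2,4-dihydroxy-6-pentylphenoxy)-6-methoxy-3-pentyl-1H-isochromen-1-one | CCCCCc1cc2cc(OC)cc(Oc3c(O)cc(O)cc3CCCCC)c2c(=O)o1
A1 | alternative 1 | 8-(4-ethoxy-2-hydroxy-6-pentylphenoxy)-6-methoxy-3-pentyl-1H-isochromen-1-one | CCCCCc1cc2cc(OC)cc(Oc3c(O)cc(OCC)cc3CCCCC)c2c(=O)o1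
A2 | alternative 1 | 8-{[(1E)-2-(2-diazoacetyl)hept-1-en-1-yl]oxy}-6-methoxy-3-pentyl-1H-isochromen-1-one | CCCCC/C(C(=O)C=[N+]=[N-])=C\Oc1cc(OC)cc2cc(CCCCC)oc(=O)c12
A3 | alternative 1 | ethoxyacetylene (ethoxyethyne) | C#COCC
A4 | alternative 2 | methyl 2-(2,4-dimethoxy-6-pentylphenoxy)-4-hydroxy-6-methylbenzoate | COC(=O)c1c(C)cc(O)cc1Oc1c(OC)cc(OC)cc1CCCCC
A5 | alternative 2 | methyl 3-(2,4-dimethoxy-6-pentylphenoxy)prop-2-ynoate | COC(=O)C#COc1c(OC)cc(OC)cc1CCCCC
A6 | alternative 2 | {[(3E)-4-methoxypenta-1,3-dien-2-yl]oxy}trimethylsilane | C=C(O[Si](C)(C)C)/C=C(\C)OC
A7 | alternative 3 | 8-(2,4-dimethoxy-6-pentylphenoxy)-6-hydroxy-3-pentyl-1H-isochromen-1-one | CCCCCc1cc2cc(O)cc(Oc3c(OC)cc(OC)cc3CCCCC)c2c(=O)o1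
A8 | alternative 3 | 4-methoxy-6-pentyl-2H-pyran-2-one | CCCCCc1cc(OC)cc(=O)o1
A9 | alternative 3 | methyl (2E)-3-(2,4-dimethoxy-6-pentylphenoxy)but-2-enoate | COC(=O)/C=C(\C)Oc1c(OC)cc(OC)cc1CCCCC
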